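The constants used here belong to no real substance; what happens was integrated by code.

In this scheme quenched electrophile cannot couple and protonated nucleophile cannot couple either, so I counted what this flask could spend before reckoning its time.

electrophile 0.020 M; nucleophile 0.0300 M; free base 0.0240 M (fed, over 20 min); protic impurity 10.0 mM; time 1.5 h; the fed solution adds 0.50 times the starting volume

    electrophile + nucleophile → acid set free + target (k1 = 0.031 L mol⁻¹ s⁻¹)
    nucleophile + acid set free ⇌ protonated nucleophile, settled at all times (K2 = 13000 L mol⁻¹)
    acid set free + free base ⇌ salt of the base, settled at all times (K3 = 100 L mol⁻¹)
    target ⇌ isomer of the product (K4 = 0.88, k4 = 0.0060 s⁻¹)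
    electrophile + protic impurity → quenched substrate (k5 = 0.31 L mol⁻¹ s⁻¹)

1. part of the electrophile that has reacted at 1.5 h
2. share of the unused nucleophile that is free and not bound as protonated nucleophile, at 1.5 h

- charges are per starting volume, the dose included; the dosed solution carries all of it
- run time (flask): 1.5 h

As pseudo-first-order constants on the charges, the quench of electrophile began at 0.186 min⁻¹, faster than the coupling at 0.0558 min⁻¹. So I gave the protic impurity its whole charge, half of the electrophile, which left 0.0100 M of electrophile to couple. Each coupling frees one acid, and I put that acid on nucleophile because K2 is 130 times K3. One coupling therefore cost two nucleophile. Nucleophile charged over twice the electrophile left to couple came to 1.50: that ratio is the cover. With the impurity's charge and the acid counted this way, a cover below one made nucleophile the limiting reagent in my count, with electrophile left over; above one, as in this flask, it made electrophile the limiting one.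

With that electrophile coupled, my count put free nucleophile in this flask at 0.00667 M after dilution, and the free share of the unused nucleophile at 50.0%. That nucleophile gives electrophile a late half-life of 0.932 h, so I took 83.6% as a rough low estimate of the reacted part. My reckoning stopped at these two estimates.

The forecast said 95% reacted (92% to 97%) and 57% free (53% to 62%), reasoning that acid “ties up a second nucleophile”. Its figures are higher than my two estimates.

The simulation gave 94.6% reacted and 58.0% free, both inside the forecast's ranges. At 0.0394 h electrophile's half-life by the quench, 0.13 h, was shorter than by coupling, 0.25 h, but at 1.50 h it had grown to 9.0 h, with protic impurity at 1.03% of its charge. This flask, at cover 1.50, ended with 5.4% of its electrophile against 41% of its nucleophile.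

The neighbour flask charged with 0.034 M of electrophile has cover 0.625, and the same count leaves 26.5% of its electrophile over. Computed, that neighbour kept 27.2% of its electrophile, with 72.8% reacted and nucleophile down to 7.42% of its charge.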